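**Conventions.** Coumarin atoms are O1, C2–C8a; ring A is the benzo ring, ring B the pyranone, ring C the carbocycle on C3. Ring C locants: C1′ (bonded to C3), C2′ (=CH), C3′ (C=O), C4′ (carbinol), C5′ (CH2), C6′ (C=O). Route compounds are 1–21; the target is 21.

## Analysis of the target

- The target 21 is a 7-methoxycoumarin whose C3 carries ring C, a cyclohex-2-ene-1,4-dione. In ring C, C1′=C2′ is the alkene, C3′ and C6′ are the ketones, C4′ is a tertiary carbinol that also bears the 3-methylbut-2-enyl group, and C5′ is a methylene.
- C4′ is the only stereocentre and is R (hydroxyl > C3′ > C5′ > side-chain CH2). Nothing else in the molecule can relay chirality to it, so it must be set by a reagent or obtained by resolution.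
- Ring C is a hydrated para-quinone. The C4′ hydroxyl is β to the C6′ ketone and α to the C3′ ketone, so loss of water gives the achiral 1,4-benzoquinone, and an acyloin shift is also open.
- Other sensitive groups: the trisubstituted side-chain alkene (acid, electrophilic oxidants), the enedione (Michael acceptor) and the lactone (hydroxide).
- The difficulty is to make an isolated oxygenated quaternary centre enantioselectively on a ring that is one elimination away from a quinone. This argues for keeping ring C aromatic as long as possible and dearomatising it at the end.
- Ring C has its two oxygens para (C3′, C6′) with the side chain next to one of them, the pattern of a 2-alkylhydroquinone monoether. It can therefore be carried as the aryl group of an arylacetate whose α-carbon and carboxyl carbon become C3 and C2.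
- Ring A carries O1 (on C8a) and C4 (on C4a) on adjacent carbons, with the C7 methoxy para to C4a. This is the imprint of an aryne that has taken up an oxygen and a carbon across its triple bond, and ring B is built on that basis from an aryne, N,N-dimethylformamide (12) and the arylacetate enolate.

## Retrosynthetic reasoning

**21 ⇒ 20.** The C6′ ketone is taken back to a methyl enol ether, giving dienone 20. No skeletal bond is cut. The gain is that ring C of 20 is a phenol plus one oxygen atom, and that the C6′ ketone, which turns the C4′ hydroxyl into a β-leaving group, appears only in the last operation. The forward hydrolysis must be mild enough not to ionise or eliminate the tertiary hydroxyl.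

**20 ⇒ 19.** The C4′–O bond is cut, leaving phenol 19. The oxygen is placed on the ortho carbon that bears the side chain. The other ortho carbon, C2′, is unsubstituted and screened by the coumarin, and the para carbon C6′ is blocked by its methoxy group. The forward reaction is an oxygen transfer from a chiral iodyl arene and is the only step that creates chirality.

**19 ⇒ 18 ⇒ 17.** Phenol 19 is traced to its methoxymethyl ether 18, and 18 to bromide 17. The acetal is needed because a free phenol would be arylated by the aryne and deprotonated by the enolate. The C5 bromine is not part of the target; it is what makes the annulation regioselective, and it is removed afterwards by palladium-catalysed reduction without touching the alkenes.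

**17 ⇒ 4 + 12 + 11.** Four bonds of ring B are cut at once: O1–C8a and C4–C4a on ring A, C3–C4, and O1–C2.
- This leaves aryne precursor 4 (ring A), 12 (C4 with its hydrogen, and O1) and arylacetate 11 (C2, C3 and ring C).
- Cutting here and not at C3–C1′ avoids a cross-coupling between a 3-halocoumarin and a hindered, electron-rich arylmetal. The C3–C1′ bond is already present in 11 as its benzylic bond.
- The forward reaction must add the oxygen and carbon of 12 across the aryne in one orientation and trap the resulting quinone methide with the enolate of 11.

**4 ⇒ 2 ⇒ 1.** The C–Si and O–S bonds are cut. The two ortho bromines of 1 are equivalent, so exchanging one of them and letting silicon migrate from oxygen to carbon gives the Br/O/Si arrangement with no regiochemical question. The remaining bromine becomes the control element of the key step.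

**11 ⇒ 10.** The bond from C4′ to the side chain is cut to aryl bromide 10. A sigmatropic shift from the C3′ oxygen was not chosen because it could deliver the allyl unit to C2′ as well as to C4′; a halogen placed beforehand defines the position, and the forward step is a Stille coupling.

**10 ⇒ 8 ⇒ 7 ⇒ 6 ⇒ 5.**
- The methyl ester and the C6′ methyl ether of 10 come from opening lactone 8 and methylating the phenoxide that is set free.
- The acetal of 8 comes from phenol 7.
- The bromine of 7 is introduced on lactone 6. At that stage the C3′ oxygen is a free hydroxyl and the C6′ oxygen is acylated, so the hydroxyl alone directs and the less hindered ortho carbon is attacked.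
- Lactone 6 comes from homogentisic acid 5. Only the ortho hydroxyl can lactonise, which is what tells the two phenolic oxygens apart.

## Alternatives that were turned down

**Alternative 1:** Ring C would be taken to the para-quinone dimethyl monoketal A2 (reachable from 19 by oxidation in methanol). The C4′ oxygen would be introduced as part of a C4′–C5′ epoxide, A1.
- Forward key step: Ph3COOH, NaN(SiMe3)2 and diisopropyl tartrate add peroxide to C5′, the unsubstituted β-carbon of the C3′ enone, and the enolate closes on oxygen at C4′.
- For: the reagent system is designed for quinone monoketals, and C5′ is the only unhindered electrophilic carbon, so site selectivity is built in. On predictability of enantiocontrol this alternative is at least as strong as the iodyl oxygenation chosen here.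
- Against: A1 has one oxygen too many. The target needs C5′ as a methylene, so the secondary C5′–O bond must be cleaved reductively while the tertiary C4′–O bond stays. The only ketone in A1 is C3′, and electron-transfer opening of an α,β-epoxy ketone breaks the α C–O bond, here C4′–O, which is the wrong one. Unmasking C6′ first makes both epoxide carbons α to a ketone, and the enedione itself is reducible. The sequence is also longer (oxidation, epoxidation, opening, deketalisation against oxygenation and hydrolysis).
- Comparison: the chosen route puts exactly one oxygen on C4′ and none on C5′, so no reductive step is needed.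

**Alternative 2:** The C3′–C4′ bond would be cut and ring C closed from the acyclic keto aldehyde A4 to the cyclohexanone A3.
- Forward key step: a chiral aminoindanol-derived triazolium salt with Et3N forms the Breslow intermediate at the C3′ aldehyde, which adds to the C4′ ketone (intramolecular crossed benzoin).
- For: the step is catalytic, forms a C–C bond and gives the α-ketol with its quaternary carbinol directly. On these points it is stronger than a stoichiometric chiral oxidant.
- Against: A3 is far from the target. It lacks the coumarin and the C1′=C2′ alkene, and C6′ is at the alcohol oxidation level. Attaching the coumarin at C1′ would need regioselective enolisation between C1′ and C5′, an arylation and a dehydrogenation, all with a tertiary β-hydroxy ketone exposed to base. A4 itself has a β,γ-unsaturated ketone that can conjugate under amine base, two enolisable carbonyls, and a second, uncontrolled stereocentre at the silyloxy carbon.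
- Comparison: the chosen route takes ring C with all its substituents from the benzene ring of 5 and joins it to the coumarin while ring B is formed, which is far shorter.

**Alternative 3:** The C6′–C1′ and C2′–C3′ bonds would be cut, assembling ring C from the chiral cyclobutane-1,2-dione A6 and 3-ethynyl-7-methoxycoumarin A7 to give A5, the triethylsilyl ether of the target.
- Forward key step: zerovalent nickel (Ni(cod)2, PMe3) inserts into the strained C3′–C6′ acyl–acyl bond, the alkyne inserts, and reductive elimination closes the enedione.
- For: this is the most convergent plan. Two C–C bonds and the full skeleton at the final oxidation level are formed in one step with the stereocentre already in place, and only a desilylation remains. On convergence, and in avoiding a late dearomatisation, it is stronger than the chosen route.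
- Against: the aryl-bearing alkyne carbon must bond to C6′ and not C3′, and only the steric difference between the two acyl termini controls this. Terminal alkynes oligomerise on zerovalent nickel, and acyl–metal species can lose CO. A6 can eliminate silanol from C4′ to give an achiral cyclobutenedione, which would destroy the stereocentre. Its enantioselective preparation is a separate multi-step problem. The insertion is not established for saturated 1,2-diones.
- Comparison: the chosen route has one unproven step, placed where a stepwise version with the same bonds is available, and its intermediates are robust aromatics up to the penultimate step.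

Key step: step 8

**Remark.** The facial sense of oxygen transfer in step 11 cannot be derived from the reagent structure alone. The enantiomer of the reagent that gives (R) at C4′ is used.

## Route

Step 1
Reactants: 1 2,6-dibromo-4-methoxyphenol
Product: 2 (2,6-dibromo-4-methoxyphenoxy)trimethylsilane
Conditions: (Me3Si)2NH, THF, reflux
Reagents that add atoms: hexamethyldisilazane, C[Si](C)(C)N[Si](C)(C)C
Why: O-silylation of a phenol with a silazane; ammonia is the only by-product, so the moisture-sensitive aryl silyl ether can be used after evaporation.

Step 2
Reactants: 2 (2,6-dibromo-4-methoxyphenoxy)trimethylsilane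
Product: 4 2-bromo-4-methoxy-6-(trimethylsilyl)phenyl trifluoromethanesulfonate, via lithium 2-bromo-4-methoxy-6-(trimethylsilyl)phenoxide 3 (not isolated)
Conditions: n-BuLi (1.0 equiv), THF, −78 °C; then Tf2O, −78 °C → 0 °C
Reagents that add atoms: trifluoromethanesulfonic anhydride, O=S(=O)(OS(=O)(=O)C(F)(F)F)C(F)(F)F
Why: Bromine–lithium exchange at one of the two equivalent C–Br bonds is followed by a 1,3 O→C silyl shift (retro-Brook rearrangement) driven by phenoxide formation, and the phenoxide is triflated in the same flask; this is the standard entry to ortho-silylaryl triflates, and one equivalent of n-BuLi leaves the second bromine in place.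

Step 3
Reactants: 5 homogentisic acid
Product: 6 5-hydroxybenzofuran-2(3H)-one
Conditions: TsOH·H2O (cat.), toluene, reflux, Dean–Stark
Reagents that add atoms: none
Why: Acid-catalysed lactonisation of a 2-hydroxyphenylacetic acid with removal of water; only the ortho hydroxyl can close the five-membered ring, so the two phenolic oxygens become different.

Step 4
Reactants: 6 5-hydroxybenzofuran-2(3H)-one
Product: 7 6-bromo-5-hydroxybenzofuran-2(3H)-one
Conditions: NBS, MeCN, 0 °C
Reagents that add atoms: N-bromosuccinimide, O=C1CCC(=O)N1Br
Why: Electrophilic aromatic bromination directed by the free hydroxyl, whose para position is blocked; C6 (the future C4′) is unhindered and para to the carbon bearing the lactone methylene, whereas C4 is wedged between the hydroxyl and the fused five-membered ring, so bromine should enter at C6.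

Step 5
Reactants: 7 6-bromo-5-hydroxybenzofuran-2(3H)-one
Product: 8 6-bromo-5-(methoxymethoxy)benzofuran-2(3H)-one
Conditions: MOMCl, iPr2NEt, CH2Cl2, 0 °C → rt
Reagents that add atoms: chloromethyl methyl ether, COCCl
Why: O-alkylation of an acidic ortho-bromophenol with a hindered amine base that does not open the lactone; any O-alkylated lactone enol would revert to the lactone on aqueous work-up.

Step 6
Reactants: 8 6-bromo-5-(methoxymethoxy)benzofuran-2(3H)-one
Product: 10 methyl [4-bromo-2-methoxy-5-(methoxymethoxy)phenyl]acetate, via potassium 5-bromo-2-(2-methoxy-2-oxoethyl)-4-(methoxymethoxy)phenoxide 9 (not isolated)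
Conditions: K2CO3, MeOH, 0 °C → rt; then MeI, rt → 40 °C
Reagents that add atoms: methanol, CO; iodomethane, CI
Why: Methanolysis of the activated phenolic lactone frees the phenoxide, which is methylated in the same flask (Williamson ether synthesis); MeI is added only after ring opening so that the acidic lactone methylene is not C-methylated.

Step 7
Reactants: 10 methyl [4-bromo-2-methoxy-5-(methoxymethoxy)phenyl]acetate
Product: 11 methyl [2-methoxy-5-(methoxymethoxy)-4-(3-methylbut-2-enyl)phenyl]acetate
Conditions: Bu3SnCH2CH=CMe2, Pd(PPh3)4, DMF, 100 °C
Reagents that add atoms: tributyl(3-methylbut-2-enyl)stannane, CCCC[Sn](CCCC)(CCCC)CC=C(C)C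
Why: Stille coupling; the allylpalladium intermediate reductively eliminates from its less hindered primary terminus, so the linear 3-methylbut-2-enyl arene is expected, and the ester, the acetal and the benzylic C–H bonds are untouched under these neutral conditions.

Step 8
Reactants: 4 2-bromo-4-methoxy-6-(trimethylsilyl)phenyl trifluoromethanesulfonate, 12 N,N-dimethylformamide, 11 methyl [2-methoxy-5-(methoxymethoxy)-4-(3-methylbut-2-enyl)phenyl]acetate
Product: 17 5-bromo-7-methoxy-3-[2-methoxy-5-(methoxymethoxy)-4-(3-methylbut-2-enyl)phenyl]coumarin, via 3-bromo-5-methoxybenzyne 13 (not isolated), via benzoxete 14 (not isolated), via ortho-quinone methide 15 (not isolated), via chlorozinc enolate 16 (not isolated)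
Conditions: 4, CsF, DMF (12 as solvent), rt; then 16 [from 11: LiN(SiMe3)2, THF, −78 °C; ZnCl2, −78 → 0 °C], rt → 50 °C
Reagents that add atoms: none
Why: Proposed new method: the closest known reaction is the three-component coumarin synthesis from arynes, a formamide and doubly activated methylene compounds, and the extension is the use of the zinc enolate of a mono-activated arylacetate together with an aryne that carries an ortho bromine. CsF removes Me3SiF and triflate from 4 to give aryne 13, and the carbonyl oxygen of 12, present as solvent and so in large excess over any other nucleophile, adds to the aryne carbon remote from bromine (future C8a) so that the aryl anion develops at the future C4a next to the inductively withdrawing C–Br bond. That anion closes on the iminium carbon (4-exo-trig) to benzoxete 14, whose strain is released by ring opening to ortho-quinone methide 15. Zinc enolate 16 adds to the exocyclic carbon of 15 (C3–C4), the phenoxide attacks the ester carbonyl in a 6-exo-trig acyl substitution that closes ring B (O1–C2), and Me2NH is expelled from C4 to give the pyranone. The one selectivity needed is the orientation of addition to the aryne: an ortho halogen biases the aryne strongly toward attack at the distal carbon, whereas the methoxy group two positions further away exerts only a weak, here opposing, inductive effect, so the 5-bromo-7-methoxy pattern should dominate. Transmetallation to zinc lowers the basicity of the ester enolate so that it survives DMF without self-condensation, and adding it after aryne generation has begun keeps it away from free aryne. No stereocentre is formed.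

Step 9
Reactants: 17 5-bromo-7-methoxy-3-[2-methoxy-5-(methoxymethoxy)-4-(3-methylbut-2-enyl)phenyl]coumarin
Product: 18 7-methoxy-3-[2-methoxy-5-(methoxymethoxy)-4-(3-methylbut-2-enyl)phenyl]coumarin
Conditions: Pd(OAc)2 (cat.), PPh3, HCO2H, Et3N, DMF, 80 °C
Reagents that add atoms: none
Why: Palladium-catalysed transfer hydrogenolysis of an aryl bromide (oxidative addition, formate exchange, loss of CO2, C–H reductive elimination); a homogeneous phosphine catalyst with formate should not reduce the trisubstituted side-chain alkene or the coumarin C3=C4 bond.

Step 10
Reactants: 18 7-methoxy-3-[2-methoxy-5-(methoxymethoxy)-4-(3-methylbut-2-enyl)phenyl]coumarin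
Product: 19 3-[5-hydroxy-2-methoxy-4-(3-methylbut-2-enyl)phenyl]-7-methoxycoumarin
Conditions: HCl (1.25 M in MeOH), rt
Reagents that add atoms: none
Why: Acid-catalysed acetal exchange removes the methoxymethyl group as dimethoxymethane; the aryl methyl ethers and the lactone are inert, and dilute acid at room temperature should not cyclise the phenol onto the neighbouring alkene.

Step 11
Reactants: 19 3-[5-hydroxy-2-methoxy-4-(3-methylbut-2-enyl)phenyl]-7-methoxycoumarin
Product: 20 3-[(4R)-4-hydroxy-6-methoxy-4-(3-methylbut-2-enyl)-3-oxocyclohexa-1,5-dien-1-yl]-7-methoxycoumarin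
Conditions: 3,3′-diiodyl-2,2′-dimethoxy-1,1′-binaphthyl (preformed; reagent enantiomer chosen for the (R)-carbinol), THF, −20 °C → rt; aq. NaHCO3
Reagents that add atoms: 3,3′-diiodyl-2,2′-dimethoxy-1,1′-binaphthyl, COc1c(I(=O)=O)cc2ccccc2c1-c1c(OC)c(I(=O)=O)cc2ccccc12 (the SMILES gives the constitution)
Why: Hydroxylative phenol dearomatisation: the phenol exchanges onto pentavalent iodine and an oxo ligand is passed to the ortho carbon in a [2,3]-type shift; as with other 2-alkylphenols the substituted ortho carbon C4′ is oxygenated in preference to the unsubstituted C2′, and the chiral biaryl backbone of the reagent differentiates the two faces of the bound phenol and so sets C4′; a preformed iodyl reagent is used so that no peracid meets the side-chain alkene.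

Step 12
Reactants: 20 3-[(4R)-4-hydroxy-6-methoxy-4-(3-methylbut-2-enyl)-3-oxocyclohexa-1,5-dien-1-yl]-7-methoxycoumarin
Product: 21 3-[(4R)-4-hydroxy-4-(3-methylbut-2-enyl)-3,6-dioxocyclohex-1-en-1-yl]-7-methoxycoumarin
Conditions: oxalic acid, THF/H2O, 0 °C → rt
Reagents that add atoms: water, O
Why: Enol ether hydrolysis: protonation at C5′ gives a methoxy-stabilised cation at C6′, water adds and methanol leaves; no bond to C4′ is touched, so the R configuration is carried over, and weak acid at low temperature is chosen to keep the β-hydroxy ketone from losing water.

## Compound list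

1 | 2,6-dibromo-4-methoxyphenol | COc1cc(Br)c(O)c(Br)c1 | starting material
2 | (2,6-dibromo-4-methoxyphenoxy)trimethylsilane | COc1cc(Br)c(O[Si](C)(C)C)c(Br)c1 | intermediate
3 | lithium 2-bromo-4-methoxy-6-(trimethylsilyl)phenoxide | COc1cc(Br)c([O-])c([Si](C)(C)C)c1.[Li+] | intermediate
4 | 2-bromo-4-methoxy-6-(trimethylsilyl)phenyl trifluoromethanesulfonate | COc1cc(Br)c(OS(=O)(=O)C(F)(F)F)c([Si](C)(C)C)c1 | intermediate
5 | homogentisic acid (2,5-dihydroxyphenylacetic acid) | OC(=O)Cc1cc(O)ccc1O | starting material
6 | 5-hydroxybenzofuran-2(3H)-one | O=C1Cc2cc(O)ccc2O1 | intermediate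
7 | 6-bromo-5-hydroxybenzofuran-2(3H)-one | O=C1Cc2cc(O)c(Br)cc2O1 | intermediate
8 | 6-bromo-5-(methoxymethoxy)benzofuran-2(3H)-one | O=C1Cc2cc(OCOC)c(Br)cc2O1 | intermediate
9 | potassium 5-bromo-2-(2-methoxy-2-oxoethyl)-4-(methoxymethoxy)phenoxide | COC(=O)Cc1cc(OCOC)c(Br)cc1[O-].[K+] | intermediate
10 | methyl [4-bromo-2-methoxy-5-(methoxymethoxy)phenyl]acetate | COC(=O)Cc1cc(OCOC)c(Br)cc1OC | intermediate
11 | methyl [2-methoxy-5-(methoxymethoxy)-4-(3-methylbut-2-enyl)phenyl]acetate | COC(=O)Cc1cc(OCOC)c(CC=C(C)C)cc1OC | intermediate
12 | N,N-dimethylformamide | CN(C)C=O | starting material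
13 | 3-bromo-5-methoxybenzyne | COC1=CC#CC(Br)=C1 | intermediate
14 | 3-bromo-5-methoxy-N,N-dimethyl-2H-benzoxet-2-amine (racemic) | COc1cc(Br)c2C(N(C)C)Oc2c1 | intermediate
15 | 5-bromo-6-[(dimethylamino)methylidene]-3-methoxycyclohexa-2,4-dien-1-one | COC1=CC(=O)C(=CN(C)C)C(Br)=C1 | intermediate
16 | chlorozinc enolate of 11 (O-bound form) | COC(O[Zn]Cl)=Cc1cc(OCOC)c(CC=C(C)C)cc1OC | intermediate
17 | 5-bromo-7-methoxy-3-[2-methoxy-5-(methoxymethoxy)-4-(3-methylbut-2-enyl)phenyl]coumarin | COc1cc(Br)c2cc(-c3cc(OCOC)c(CC=C(C)C)cc3OC)c(=O)oc2c1 | intermediate
18 | 7-methoxy-3-[2-methoxy-5-(methoxymethoxy)-4-(3-methylbut-2-enyl)phenyl]coumarin | COc1ccc2cc(-c3cc(OCOC)c(CC=C(C)C)cc3OC)c(=O)oc2c1 | intermediate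
19 | 3-[5-hydroxy-2-methoxy-4-(3-methylbut-2-enyl)phenyl]-7-methoxycoumarin | COc1ccc2cc(-c3cc(O)c(CC=C(C)C)cc3OC)c(=O)oc2c1 | intermediate
20 | 3-[(4R)-4-hydroxy-6-methoxy-4-(3-methylbut-2-enyl)-3-oxocyclohexa-1,5-dien-1-yl]-7-methoxycoumarin | COc1ccc2cc(C3=CC(=O)[C@@](O)(CC=C(C)C)C=C3OC)c(=O)oc2c1 | intermediate
21 | 3-[(4R)-4-hydroxy-4-(3-methylbut-2-enyl)-3,6-dioxocyclohex-1-en-1-yl]-7-methoxycoumarin | COc1ccc2cc(C3=CC(=O)[C@@](O)(CC=C(C)C)CC3=O)c(=O)oc2c1 | target

## Step count and least certain steps

Total: 12 steps. Longest linear sequence: 10 steps (5 → 21, steps 3–12); the aryne precursor branch (steps 1–2) joins at step 8.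

**Step 8 (key step, proposed new method).**
- What may go wrong: the ester zinc enolate is far more basic and nucleophilic than the dicarbonyl partners for which this annulation is established. It may add directly to the aryne, be protonated, or condense with itself in DMF before the quinone methide is available. Lesser risks are partial addition in the reverse orientation and loss of bromide from the ortho-bromoaryl anion before it closes on the iminium carbon.
- Fallback, from 4, 12 and 11, returning at 17, using known reactions only and forming the same four bonds in stages:
  - 4 is treated with CsF in DMF without a carbon nucleophile and the adduct is hydrolysed, a known outcome of aryne insertion into a formamide. With the same bromine-controlled orientation this gives 6-bromo-2-hydroxy-4-methoxybenzaldehyde F1.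
  - 11 is saponified (LiOH, THF/H2O) to [2-methoxy-5-(methoxymethoxy)-4-(3-methylbut-2-enyl)phenyl]acetic acid F2.
  - The phenol of F1 is acylated with F2 (EDC·HCl, DMAP, CH2Cl2) to 3-bromo-2-formyl-5-methoxyphenyl [2-methoxy-5-(methoxymethoxy)-4-(3-methylbut-2-enyl)phenyl]acetate F3.
  - DBU closes ring B by intramolecular Knoevenagel condensation, the classical Perkin-type 3-arylcoumarin synthesis, giving 17.

**Step 11.**
- What may go wrong: poor facial selectivity of the oxygen transfer, because the phenol differs from the simple 2-alkylphenols on which such reagents perform best. Cyclodimerisation of the ortho-quinol by [4+2] addition and para attack leading to the quinone are further risks.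
- Fallback, from 19, returning at 21: racemic dearomatisation with stabilised 2-iodoxybenzoic acid in THF gives the racemic dienone F4. Hydrolysis as in step 12 gives racemic 3-[4-hydroxy-4-(3-methylbut-2-enyl)-3,6-dioxocyclohex-1-en-1-yl]-7-methoxycoumarin F5. Preparative chromatography on a chiral stationary phase then delivers 21. Control by reagent is replaced by resolution.

**Step 12.**
- What may go wrong: loss of the C4′ oxygen. The tertiary hydroxyl of 20 is allylic to the enol ether, so acid can ionise it to a methoxy-stabilised cation that collapses to the para-quinone. After hydrolysis the β-hydroxy ketone can eliminate water to the same quinone.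
- Fallback, from 20, returning at 21: the hydroxyl is masked first (TBSOTf, 2,6-lutidine, CH2Cl2, −78 °C) as the tert-butyldimethylsilyl ether of 20, F6. The less basic silyl ether oxygen is a poorer leaving group under acid. The enol ether is then hydrolysed to the tert-butyldimethylsilyl ether of 21, F7, and HF·pyridine in THF removes silicon to give 21.

**Step 7.**
- What may go wrong: partial allylic transposition giving the 1,1-dimethylallyl isomer, and slow oxidative addition into the electron-rich aryl bromide.
- Fallback, from 10, returning at 11: Stille coupling with allyltributylstannane, which has no such ambiguity, gives methyl [2-methoxy-5-(methoxymethoxy)-4-(prop-2-enyl)phenyl]acetate F8. Cross-metathesis with 2-methylbut-2-ene using the second-generation Grubbs catalyst (H2IMes)(PCy3)Cl2Ru=CHPh then gives 11.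

## Further compounds

F1 | step 8 | 6-bromo-2-hydroxy-4-methoxybenzaldehyde | COc1cc(O)c(C=O)c(Br)c1
F2 | step 8 | [2-methoxy-5-(methoxymethoxy)-4-(3-methylbut-2-enyl)phenyl]acetic acid | OC(=O)Cc1cc(OCOC)c(CC=C(C)C)cc1OC
F3 | step 8 | 3-bromo-2-formyl-5-methoxyphenyl [2-methoxy-5-(methoxymethoxy)-4-(3-methylbut-2-enyl)phenyl]acetate | COc1cc(OC(=O)Cc2cc(OCOC)c(CC=C(C)C)cc2OC)c(C=O)c(Br)c1
F4 | step 11 | racemic 3-[4-hydroxy-6-methoxy-4-(3-methylbut-2-enyl)-3-oxocyclohexa-1,5-dien-1-yl]-7-methoxycoumarin | COc1ccc2cc(C3=CC(=O)C(O)(CC=C(C)C)C=C3OC)c(=O)oc2c1
F5 | step 11 | racemic 3-[4-hydroxy-4-(3-methylbut-2-enyl)-3,6-dioxocyclohex-1-en-1-yl]-7-methoxycoumarin | COc1ccc2cc(C3=CC(=O)C(O)(CC=C(C)C)CC3=O)c(=O)oc2c1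
F6 | step 12 | 3-[(4R)-4-(tert-butyldimethylsilyloxy)-6-methoxy-4-(3-methylbut-2-enyl)-3-oxocyclohexa-1,5-dien-1-yl]-7-methoxycoumarin | COc1ccc2cc(C3=CC(=O)[C@@](O[Si](C)(C)C(C)(C)C)(CC=C(C)C)C=C3OC)c(=O)oc2c1
F7 | step 12 | 3-[(4R)-4-(tert-butyldimethylsilyloxy)-4-(3-methylbut-2-enyl)-3,6-dioxocyclohex-1-en-1-yl]-7-methoxycoumarin | COc1ccc2cc(C3=CC(=O)[C@@](O[Si](C)(C)C(C)(C)C)(CC=C(C)C)CC3=O)c(=O)oc2c1
F8 | step 7 | methyl [2-methoxy-5-(methoxymethoxy)-4-(prop-2-enyl)phenyl]acetate | COC(=O)Cc1cc(OCOC)c(CC=C)cc1OC
A1 | alternative 1 | C4′–C5′ epoxide of 3-[6,6-dimethoxy-4-(3-methylbut-2-enyl)-3-oxocyclohexa-1,4-dien-1-yl]-7-methoxycoumarin, oxygen on the face that gives (R)-C4′ | COc1ccc2cc(C3=CC(=O)[C@]4(CC=C(C)C)O[C@@H]4C3(OC)OC)c(=O)oc2c1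
A2 | alternative 1 | 3-[6,6-dimethoxy-4-(3-methylbut-2-enyl)-3-oxocyclohexa-1,4-dien-1-yl]-7-methoxycoumarin | COc1ccc2cc(C3=CC(=O)C(CC=C(C)C)=CC3(OC)OC)c(=O)oc2c1
A3 | alternative 2 | (2R)-4-(tert-butyldimethylsilyloxy)-2-hydroxy-2-(3-methylbut-2-enyl)cyclohexanone | O=C1[C@@](O)(CC=C(C)C)CC(O[Si](C)(C)C(C)(C)C)CC1
A4 | alternative 2 | 4-(tert-butyldimethylsilyloxy)-9-methyl-6-oxodec-8-enal | O=CCCC(O[Si](C)(C)C(C)(C)C)CC(=O)CC=C(C)C
A5 | alternative 3 | 3-[(4R)-4-(3-methylbut-2-enyl)-3,6-dioxo-4-(triethylsilyloxy)cyclohex-1-en-1-yl]-7-methoxycoumarin | COc1ccc2cc(C3=CC(=O)[C@@](O[Si](CC)(CC)CC)(CC=C(C)C)CC3=O)c(=O)oc2c1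
A6 | alternative 3 | (3R)-3-(3-methylbut-2-enyl)-3-(triethylsilyloxy)cyclobutane-1,2-dione | O=C1[C@@](O[Si](CC)(CC)CC)(CC=C(C)C)CC1=O
A7 | alternative 3 | 3-ethynyl-7-methoxycoumarin | COc1ccc2cc(C#C)c(=O)oc2c1
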